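**Retrosynthetic overview**
- Target ⇐ hydrogenolysis of two O‑benzyl groups ⇐ one LiAlH4 operation (two CO2Et → CH2OH, benzylic oxirane → tertiary carbinol) ⇐ face‑selective epoxidation of a (Z)‑4‑benzylidene‑oxolane.
- Benzylidene‑oxolane/dihydrobenzofuran diester ⇐ one Rh(II)‑catalysed double 1,5 C–H insertion of a bis(diazo) diester; both cis‑2,3 pairs (four stereocentres) come from the chiral catalyst.
- Bis(diazo) diester ⇐ aryl iodide/(E)‑vinyl iodide ether by twofold Pd coupling with ethyl diazoacetate.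
- Bis‑iodide ⇐ benzylic bromide (5‑iodovanillin + O‑benzylvanillyl alcohol) + (E)‑2‑iodocinnamyl alcohol (aryl bromide + propargyl alcohol; hydrostannation/iodination).
- Ring order: the three benzene rings are bought; the dihydrofuran ring of the benzofuran and the oxolane close together in step 8; a transient oxirane (step 9) is opened in step 10.

Abbreviation in names: Ar = 4‑(benzyloxy)‑3‑methoxyphenyl.
Assumption: Rh2(S‑PTTL)4 is taken to give the (2R,3S) sense at both insertion sites; if the opposite sense is found, Rh2(R‑PTTL)4 is used in step 8 and nothing else changes.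

**Route**

Step 1
Reactants: 1 5‑iodovanillin; 2 [4‑(benzyloxy)‑3‑methoxyphenyl]methanol
Product: 3 4‑(ArCH2O)‑3‑iodo‑5‑methoxybenzaldehyde
Conditions: PPh3, DIAD, THF, 0 °C → rt
Reagents that add atoms: none
Why: Mitsunobu etherification of the acidic phenol (pKa ca. 7) with the primary benzylic alcohol under neutral conditions, leaving aldehyde and aryl iodide untouched; no stereocentre.

Step 2
Reactants: 3 4‑(ArCH2O)‑3‑iodo‑5‑methoxybenzaldehyde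
Product: 4 [4‑(ArCH2O)‑3‑iodo‑5‑methoxyphenyl]methanol
Conditions: NaBH4, THF/MeOH, 0 °C
Reagents that add atoms: none
Why: Chemoselective borohydride reduction of the aldehyde; aryl iodide and benzyl ethers are inert.

Step 3
Reactants: 4 [4‑(ArCH2O)‑3‑iodo‑5‑methoxyphenyl]methanol
Product: 5 2‑(ArCH2O)‑5‑(bromomethyl)‑1‑iodo‑3‑methoxybenzene
Conditions: CBr4, PPh3, CH2Cl2, 0 °C; used crude
Reagents that add atoms: carbon tetrabromide, BrC(Br)(Br)Br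
Why: Appel bromination is neutral (no HBr), so the acid‑labile dialkoxybenzyl aryl ether survives.

Step 4
Reactants: 6 1‑(benzyloxy)‑4‑bromo‑2‑methoxybenzene (Ar–Br); 7 prop‑2‑yn‑1‑ol
Product: 8 3‑Ar‑prop‑2‑yn‑1‑ol
Conditions: PdCl2(PPh3)2 (3 mol %), CuI (3 mol %), i‑Pr2NH, DMF, 80 °C
Reagents that add atoms: none
Why: Sonogashira coupling of the aryl bromide with the terminal alkyne; heating compensates for the electron‑rich arene.

Step 5
Reactants: 8 3‑Ar‑prop‑2‑yn‑1‑ol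
Product: 10 (2E)‑3‑Ar‑2‑iodoprop‑2‑en‑1‑ol, via (E)‑2‑stannyl allylic alcohol 9 (not isolated)
Conditions: Bu3SnH, PdCl2(PPh3)2 (2 mol %), THF, rt; then I2, CH2Cl2, 0 °C
Reagents that add atoms: iodine, II
Why: Pd‑catalysed syn‑hydrostannation puts tin on the carbinol‑side carbon (hydroxyl‑directed) and iododestannylation proceeds with retention, so iodine ends trans to the aryl group, the geometry that later keeps the arene away from the carbenoid.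

Step 6
Reactants: 10 (2E)‑3‑Ar‑2‑iodoprop‑2‑en‑1‑ol; 5 2‑(ArCH2O)‑5‑(bromomethyl)‑1‑iodo‑3‑methoxybenzene
Product: 12 2‑(ArCH2O)‑1‑iodo‑5‑({[(2E)‑3‑Ar‑2‑iodoprop‑2‑en‑1‑yl]oxy}methyl)‑3‑methoxybenzene, via sodium alkoxide 11 (not isolated)
Conditions: NaH, THF, 0 °C; then 5, 0 °C → rt
Reagents that add atoms: none
Why: Williamson ether synthesis (SN2 at the reactive benzylic bromide); using the allylic partner as the nucleophile excludes SN2′ scrambling and keeps the alkene geometry.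

Step 7
Reactants: 12 bis‑iodide ether; 13 ethyl diazoacetate (3 equiv)
Product: 14 ethyl (3Z)‑4‑Ar‑3‑({[4‑(ArCH2O)‑3‑(1‑diazo‑2‑ethoxy‑2‑oxoethyl)‑5‑methoxyphenyl]methoxy}methyl)‑2‑diazobut‑3‑enoate
Conditions: Pd(PPh3)4 (10 mol %), Ag2CO3 (1.0 equiv), Et3N (20 mol %), toluene, rt, dark
Reagents that add atoms: none
Why: Pd(0)‑catalysed cross‑coupling of C(sp2)–I with the C–H of a diazoacetate (diazo group retained) is established for both aryl and vinyl iodides and is applied here twice, with retention of the vinyl geometry.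

Step 8
Reactants: 14 bis(diazo) diester
Product: 16 ethyl (2R,3S)‑2‑Ar‑5‑[(2R,3S,4Z)‑4‑(Ar‑methylidene)‑3‑(ethoxycarbonyl)oxolan‑2‑yl]‑7‑methoxy‑2,3‑dihydro‑1‑benzofuran‑3‑carboxylate, via monocyclised dihydrobenzofuran vinyldiazoacetate 15 (not isolated)
Conditions: Rh2(S‑PTTL)4 (2 mol %), toluene, 4 Å MS, −60 °C, slow addition of 14
Reagents that add atoms: none
Why: Proposed new method: both diazo groups give donor/acceptor Rh carbenoids (aryl and 2‑substituted styryl type), each with an ether‑ and arene‑activated benzylic C–H five atoms away, so two independent 1,5 C–H insertions close the dihydrofuran ring of the benzofuran and the oxolane in one flask; the chiral carboxylate pocket selects one enantiotopic C–H and one carbenoid face at each site and the concerted hydride‑transfer‑like transition state gives the cis pair in both rings, which are stereochemically homologous [O–CH(aryl)–CH(CO2Et)–C(sp2), same spatial sense], so one catalyst serves both; the closest known reaction is the cis‑selective enantioselective C–H insertion of 2‑(benzyloxy)aryl diazoacetates to 2‑aryl‑2,3‑dihydrobenzofuran‑3‑carboxylates, the vinyl half and the twofold use being the extension, and the trans aryl group on the vinylcarbenoid blocks indene formation and vinylogous attack.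

Step 9
Reactants: 16 benzylidene‑oxolane diester
Product: 17 ethyl (2R,3S)‑2‑Ar‑5‑[(2R,3S,6R,7R)‑2‑Ar‑7‑(ethoxycarbonyl)‑1,5‑dioxaspiro[2.4]heptan‑6‑yl]‑7‑methoxy‑2,3‑dihydro‑1‑benzofuran‑3‑carboxylate
Conditions: dimethyldioxirane (acetone solution), CH2Cl2, −20 °C; used crude
Reagents that add atoms: dimethyldioxirane, CC1(C)OO1
Why: Neutral epoxidation of the trisubstituted styrene from the face anti to the cis C2‑aryl and C3‑ester groups sets the C–O bond of the future tertiary carbinol (the benzylic oxirane centre is erased in step 10).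

Step 10
Reactants: 17 spiro‑oxirane diester
Product: 18 (3S,4R,5R)‑3‑(ArCH2)‑5‑[(2R,3R)‑2‑Ar‑3‑(hydroxymethyl)‑7‑methoxy‑2,3‑dihydro‑1‑benzofuran‑5‑yl]‑4‑(hydroxymethyl)oxolan‑3‑ol
Conditions: LiAlH4 (excess), THF, 0 °C → rt; Fieser work‑up
Reagents that add atoms: none
Why: Hydride reduces both esters faster than it enolises them (cis pairs kept) and opens the oxirane by SN2 at the less substituted benzylic carbon, leaving the tertiary alcohol with its configuration intact.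

Step 11
Reactants: 18 bis(benzyl ether)
Product: 19 (3S,4R,5R)‑5‑[(2R,3R)‑2‑(4‑hydroxy‑3‑methoxyphenyl)‑3‑(hydroxymethyl)‑7‑methoxy‑2,3‑dihydro‑1‑benzofuran‑5‑yl]‑3‑[(4‑hydroxy‑3‑methoxyphenyl)methyl]‑4‑(hydroxymethyl)oxolan‑3‑ol (CNP0284796.1)
Conditions: H2 (1 atm), 10 % Pd/C, EtOAc/MeOH, rt, monitored closely
Reagents that add atoms: none
Why: Hydrogenolysis of the two primary aryl benzyl ethers under neutral conditions is faster than cleavage of the secondary cyclic benzylic C–O bonds, and no acid is present to epimerise the cis benzylic centres.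

**Compound list**
1 | 5‑iodovanillin (4‑hydroxy‑3‑iodo‑5‑methoxybenzaldehyde) | COc1cc(C=O)cc(I)c1O | starting material
2 | [4‑(benzyloxy)‑3‑methoxyphenyl]methanol | COc1cc(CO)ccc1OCc1ccccc1 | starting material
3 | 4‑(ArCH2O)‑3‑iodo‑5‑methoxybenzaldehyde | COc1cc(C=O)cc(I)c1OCc1ccc(OCc2ccccc2)c(OC)c1 | intermediate
4 | [4‑(ArCH2O)‑3‑iodo‑5‑methoxyphenyl]methanol | COc1cc(CO)cc(I)c1OCc1ccc(OCc2ccccc2)c(OC)c1 | intermediate
5 | 2‑(ArCH2O)‑5‑(bromomethyl)‑1‑iodo‑3‑methoxybenzene | COc1cc(CBr)cc(I)c1OCc1ccc(OCc2ccccc2)c(OC)c1 | intermediate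
6 | 1‑(benzyloxy)‑4‑bromo‑2‑methoxybenzene | COc1cc(Br)ccc1OCc1ccccc1 | starting material
7 | prop‑2‑yn‑1‑ol | OCC#C | starting material
8 | 3‑Ar‑prop‑2‑yn‑1‑ol | COc1cc(C#CCO)ccc1OCc1ccccc1 | intermediate
9 | (2E)‑3‑Ar‑2‑(tributylstannyl)prop‑2‑en‑1‑ol (not isolated) | CCCC[Sn](CCCC)(CCCC)/C(CO)=C/c1ccc(OCc2ccccc2)c(OC)c1 | intermediate
10 | (2E)‑3‑Ar‑2‑iodoprop‑2‑en‑1‑ol | OC/C(I)=C\c1ccc(OCc2ccccc2)c(OC)c1 | intermediate
11 | sodium (2E)‑3‑Ar‑2‑iodoprop‑2‑en‑1‑olate (not isolated) | [Na+].[O-]C/C(I)=C\c1ccc(OCc2ccccc2)c(OC)c1 | intermediate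
12 | 2‑(ArCH2O)‑1‑iodo‑5‑({[(2E)‑3‑Ar‑2‑iodoprop‑2‑en‑1‑yl]oxy}methyl)‑3‑methoxybenzene | COc1cc(COC/C(I)=C\c2ccc(OCc3ccccc3)c(OC)c2)cc(I)c1OCc1ccc(OCc2ccccc2)c(OC)c1 | intermediate
13 | ethyl diazoacetate | CCOC(=O)C=[N+]=[N-] | starting material
14 | ethyl (3Z)‑4‑Ar‑3‑({[4‑(ArCH2O)‑3‑(1‑diazo‑2‑ethoxy‑2‑oxoethyl)‑5‑methoxyphenyl]methoxy}methyl)‑2‑diazobut‑3‑enoate | CCOC(=O)C(=[N+]=[N-])/C(COCc1cc(OC)c(OCc2ccc(OCc3ccccc3)c(OC)c2)c(C(=[N+]=[N-])C(=O)OCC)c1)=C/c1ccc(OCc2ccccc2)c(OC)c1 | intermediate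
15 | ethyl (2R,3S)‑2‑Ar‑5‑({[(2Z)‑3‑Ar‑2‑(1‑diazo‑2‑ethoxy‑2‑oxoethyl)prop‑2‑en‑1‑yl]oxy}methyl)‑7‑methoxy‑2,3‑dihydro‑1‑benzofuran‑3‑carboxylate (not isolated) | CCOC(=O)C(=[N+]=[N-])/C(COCc1cc(OC)c2c(c1)[C@H](C(=O)OCC)[C@H](c1ccc(OCc3ccccc3)c(OC)c1)O2)=C/c1ccc(OCc2ccccc2)c(OC)c1 | intermediate
16 | ethyl (2R,3S)‑2‑Ar‑5‑[(2R,3S,4Z)‑4‑(Ar‑methylidene)‑3‑(ethoxycarbonyl)oxolan‑2‑yl]‑7‑methoxy‑2,3‑dihydro‑1‑benzofuran‑3‑carboxylate | COc1cc(/C=C2\CO[C@@H](c3cc(OC)c4c(c3)[C@H](C(=O)OCC)[C@H](c3ccc(OCc5ccccc5)c(OC)c3)O4)[C@H]2C(=O)OCC)ccc1OCc1ccccc1 | intermediate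
17 | ethyl (2R,3S)‑2‑Ar‑5‑[(2R,3S,6R,7R)‑2‑Ar‑7‑(ethoxycarbonyl)‑1,5‑dioxaspiro[2.4]heptan‑6‑yl]‑7‑methoxy‑2,3‑dihydro‑1‑benzofuran‑3‑carboxylate | COc1cc([C@H]2O[C@@]23CO[C@@H](c4cc(OC)c5c(c4)[C@H](C(=O)OCC)[C@H](c4ccc(OCc6ccccc6)c(OC)c4)O5)[C@H]3C(=O)OCC)ccc1OCc1ccccc1 | intermediate
18 | (3S,4R,5R)‑3‑(ArCH2)‑5‑[(2R,3R)‑2‑Ar‑3‑(hydroxymethyl)‑7‑methoxy‑2,3‑dihydro‑1‑benzofuran‑5‑yl]‑4‑(hydroxymethyl)oxolan‑3‑ol | COc1cc(C[C@@]2(O)CO[C@@H](c3cc(OC)c4c(c3)[C@H](CO)[C@H](c3ccc(OCc5ccccc5)c(OC)c3)O4)[C@H]2CO)ccc1OCc1ccccc1 | intermediate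
19 | (3S,4R,5R)‑5‑[(2R,3R)‑2‑(4‑hydroxy‑3‑methoxyphenyl)‑3‑(hydroxymethyl)‑7‑methoxy‑2,3‑dihydro‑1‑benzofuran‑5‑yl]‑3‑[(4‑hydroxy‑3‑methoxyphenyl)methyl]‑4‑(hydroxymethyl)oxolan‑3‑ol | COc1cc(C[C@@]2(O)CO[C@@H](c3cc(OC)c4c(c3)[C@H](CO)[C@H](c3ccc(O)c(OC)c3)O4)[C@H]2CO)ccc1O | target

**Step count and risks**
Total: 11 steps. Longest linear sequence: 9 steps (steps 1, 2, 3, 6, 7, 8, 9, 10, 11).

Most likely to fail:

1. Step 8 (one catalyst must serve two different carbenoids, and the second diazo group is present while the first ring closes). The fallback closes the rings one after the other, each with its own catalyst. It sets out from 3: Pd/Ag2CO3 coupling with 13 gives the aryl diazoacetate aldehyde F1; Rh2(S‑PTTL)4 (toluene, −60 °C) closes it to the cis‑dihydrobenzofuran aldehyde F2; NaBH4 gives the benzylic alcohol F3 and CBr4/PPh3 the benzylic bromide F4; Ag2O‑mediated etherification with 10 (no alkoxide, so the cis ester is not epimerised) gives the dihydrobenzofuran vinyl iodide ether F5; Pd coupling of F5 with 13 gives 15, now isolated, which is closed to 16 with a catalyst chosen for the vinylcarbenoid alone (for example Rh2(DOSP)4, whichever enantiomer leads to the (2R,3S) oxolane, in hexane). It comes back to the route at 15.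

2. Step 7 (hindered ortho‑alkoxy aryl iodide; Pd may decompose the vinyl diazo product). The fallback builds the esters first and the diazo groups second. It sets out from 12: twofold Negishi‑type coupling [Pd(dba)2, Q‑Phos, THF, rt] with the Reformatsky reagent ethyl (bromozincio)acetate F6 gives the bis(acetate) diester F7; twofold Regitz diazo transfer (p‑ABSA, DBU, MeCN, 0 °C) onto the arylacetate and the β,γ‑unsaturated ester comes back to the route at 14.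

3. Step 5 (tin may add at the aryl‑side carbon, giving the wrong iodide). The fallback drops the aryl group from the vinyl arm, so no alkene geometry is needed, and brings it in after ring closure. It sets out from 7: NaI/TMSCl/H2O (MeCN) gives 2‑iodoprop‑2‑en‑1‑ol F8; Ag2O etherification with 5 gives the 2‑iodoallyl ether bis‑iodide F9; double Pd coupling with 13 gives the bis(diazo) diester F10; the Rh step as in step 8 gives the 4‑methylidene‑oxolane diester F11; dimethyldioxirane gives the spiro‑oxirane F12 (oxygen anti to the cis substituents); the aryl Grignard reagent F13 (from 6 and Mg), with 10 mol % CuI at −40 °C, opens the oxirane at CH2 to the tertiary alcohol diester F14; LiAlH4 reduces both esters and comes back to the route at 18.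

**Further compounds**
F1 | step 8 | ethyl 2‑[2‑(ArCH2O)‑5‑formyl‑3‑methoxyphenyl]‑2‑diazoacetate | CCOC(=O)C(=[N+]=[N-])c1cc(C=O)cc(OC)c1OCc1ccc(OCc2ccccc2)c(OC)c1
F2 | step 8 | ethyl (2R,3S)‑2‑Ar‑5‑formyl‑7‑methoxy‑2,3‑dihydro‑1‑benzofuran‑3‑carboxylate | O=Cc1cc(OC)c2c(c1)[C@H](C(=O)OCC)[C@H](c1ccc(OCc3ccccc3)c(OC)c1)O2
F3 | step 8 | ethyl (2R,3S)‑2‑Ar‑5‑(hydroxymethyl)‑7‑methoxy‑2,3‑dihydro‑1‑benzofuran‑3‑carboxylate | OCc1cc(OC)c2c(c1)[C@H](C(=O)OCC)[C@H](c1ccc(OCc3ccccc3)c(OC)c1)O2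
F4 | step 8 | ethyl (2R,3S)‑2‑Ar‑5‑(bromomethyl)‑7‑methoxy‑2,3‑dihydro‑1‑benzofuran‑3‑carboxylate | BrCc1cc(OC)c2c(c1)[C@H](C(=O)OCC)[C@H](c1ccc(OCc3ccccc3)c(OC)c1)O2
F5 | step 8 | ethyl (2R,3S)‑2‑Ar‑5‑({[(2E)‑3‑Ar‑2‑iodoprop‑2‑en‑1‑yl]oxy}methyl)‑7‑methoxy‑2,3‑dihydro‑1‑benzofuran‑3‑carboxylate | COc1cc(/C=C(I)\COCc2cc(OC)c3c(c2)[C@H](C(=O)OCC)[C@H](c2ccc(OCc4ccccc4)c(OC)c2)O3)ccc1OCc1ccccc1
F6 | step 7 | ethyl (bromozincio)acetate | CCOC(=O)C[Zn]Br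
F7 | step 7 | ethyl (3Z)‑4‑Ar‑3‑({[4‑(ArCH2O)‑3‑(2‑ethoxy‑2‑oxoethyl)‑5‑methoxyphenyl]methoxy}methyl)but‑3‑enoate | CCOC(=O)C/C(COCc1cc(OC)c(OCc2ccc(OCc3ccccc3)c(OC)c2)c(CC(=O)OCC)c1)=C/c1ccc(OCc2ccccc2)c(OC)c1
F8 | step 5 | 2‑iodoprop‑2‑en‑1‑ol | OCC(I)=C
F9 | step 5 | 2‑(ArCH2O)‑1‑iodo‑5‑{[(2‑iodoprop‑2‑en‑1‑yl)oxy]methyl}‑3‑methoxybenzene | COc1cc(COCC(I)=C)cc(I)c1OCc1ccc(OCc2ccccc2)c(OC)c1
F10 | step 5 | ethyl 3‑({[4‑(ArCH2O)‑3‑(1‑diazo‑2‑ethoxy‑2‑oxoethyl)‑5‑methoxyphenyl]methoxy}methyl)‑2‑diazobut‑3‑enoate | CCOC(=O)C(=[N+]=[N-])C(=C)COCc1cc(OC)c(OCc2ccc(OCc3ccccc3)c(OC)c2)c(C(=[N+]=[N-])C(=O)OCC)c1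
F11 | step 5 | ethyl (2R,3S)‑2‑Ar‑5‑[(2R,3S)‑3‑(ethoxycarbonyl)‑4‑methylideneoxolan‑2‑yl]‑7‑methoxy‑2,3‑dihydro‑1‑benzofuran‑3‑carboxylate | C=C1CO[C@@H](c2cc(OC)c3c(c2)[C@H](C(=O)OCC)[C@H](c2ccc(OCc4ccccc4)c(OC)c2)O3)[C@H]1C(=O)OCC
F12 | step 5 | ethyl (2R,3S)‑2‑Ar‑5‑[(3R,6R,7R)‑7‑(ethoxycarbonyl)‑1,5‑dioxaspiro[2.4]heptan‑6‑yl]‑7‑methoxy‑2,3‑dihydro‑1‑benzofuran‑3‑carboxylate | C1[C@@]2(O1)CO[C@@H](c3cc(OC)c4c(c3)[C@H](C(=O)OCC)[C@H](c3ccc(OCc5ccccc5)c(OC)c3)O4)[C@H]2C(=O)OCC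
F13 | step 5 | [4‑(benzyloxy)‑3‑methoxyphenyl]magnesium bromide | COc1cc([Mg]Br)ccc1OCc1ccccc1
F14 | step 5 | ethyl (2R,3S)‑2‑Ar‑5‑[(2R,3R,4S)‑4‑(ArCH2)‑3‑(ethoxycarbonyl)‑4‑hydroxyoxolan‑2‑yl]‑7‑methoxy‑2,3‑dihydro‑1‑benzofuran‑3‑carboxylate | COc1cc(C[C@@]2(O)CO[C@@H](c3cc(OC)c4c(c3)[C@H](C(=O)OCC)[C@H](c3ccc(OCc5ccccc5)c(OC)c3)O4)[C@H]2C(=O)OCC)ccc1OCc1ccccc1
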